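**Retrosynthetic overview**
- Target ⇐ bridged pyran-3-one by catalyst-controlled ketone reduction (C3), acetylation and O7 desilylation.
- Pyran-3-one ⇐ acyclic α-diazoketone. A Cu-carbenoid adds to the remote Me2C=CH terminus, closing the 14-membered carbocycle and a gem-dimethylcyclopropane in one operation (sets C1).
- In the same flask the cyclopropyl ketone is opened at C2–C15 by the C4 oxygen, so the three-ring is traded for the tetrahydropyran.
- Diazoketone ⇐ methyl ketone (diazo transfer) ⇐ Nozaki–Hiyama–Kishi union at C7–C8 (sets C7) of a keto aldehyde and an enol triflate.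
- Keto aldehyde ⇐ (S)-linalool (source of C4); enol triflate ⇐ (E)-geranylacetone.

Assumption: (S)-(+)-linalool (coriandrol, ≥95 % ee) and (E)-geranylacetone are bought as such.

Cembrane numbering is used for the ring compounds: C1 = CH bearing C15; C2 = pyran CH2; C3 = CH–OAc; C4 = C(Me)–O; C7 = CH–OH; C8 = C(=CH2); C11=C12 = ring alkene; C15 = CMe2–O.

**Route**

Step 1
Reactants: 1 (S)-(+)-linalool
Product: 2 (3S)-3,7-dimethyl-3-(triethylsilyloxy)octa-1,6-diene
Conditions: TESOTf, 2,6-lutidine, CH2Cl2, −78 → 0 °C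
Reagents that add atoms: triethylsilyl trifluoromethanesulfonate, CC[Si](CC)(CC)OS(=O)(=O)C(F)(F)F
Why: O-silylation with a silyl triflate works even on the tertiary alcohol, and no bond to the stereocentre is touched.

Step 2
Reactants: 2 (3S)-3,7-dimethyl-3-(triethylsilyloxy)octa-1,6-diene
Product: 3 (3S)-3,7-dimethyl-3-(triethylsilyloxy)oct-6-en-2-one
Conditions: Pd(quinox)Cl2 (5 mol %), AgSbF6 (12 mol %), aq TBHP, CH2Cl2, 0 °C → rt
Reagents that add atoms: tert-butyl hydroperoxide, CC(C)(C)OO
Why: Tsuji–Wacker oxidation in its TBHP/quinox form gives the methyl ketone from the monosubstituted vinyl group even next to an allylic oxygen, while the trisubstituted alkene is inert.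

Step 3
Reactants: 3 (3S)-3,7-dimethyl-3-(triethylsilyloxy)oct-6-en-2-one
Product: 4 (4S)-4-methyl-5-oxo-4-(triethylsilyloxy)hexanal
Conditions: O3, CH2Cl2, −78 °C; Me2S, −78 °C → rt
Reagents that add atoms: ozone, [O-][O+]=O
Why: Ozonolysis with reductive work-up cleaves the only C=C left to the aldehyde; the ketone, silyl ether and quaternary stereocentre are unaffected.

Step 4
Reactants: 5 (E)-geranylacetone, (5E)-6,10-dimethylundeca-5,9-dien-2-one
Product: 6 (5E)-6,10-dimethylundeca-1,5,9-trien-2-yl trifluoromethanesulfonate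
Conditions: LDA, THF, −78 °C; PhNTf2, −78 → 0 °C; aq NH4Cl
Reagents that add atoms: N-phenylbis(trifluoromethanesulfonimide), O=S(=O)(N(c1ccccc1)S(=O)(=O)C(F)(F)F)C(F)(F)F
Why: Kinetic enolisation of the methyl ketone at CH3 followed by O-triflation gives the 2-triflyloxy-1-alkene, and the E alkene is not touched.

Step 5
Reactants: 4 (4S)-4-methyl-5-oxo-4-(triethylsilyloxy)hexanal; 6 (5E)-6,10-dimethylundeca-1,5,9-trien-2-yl trifluoromethanesulfonate
Product: 7 (3S,6R,10E)-6-hydroxy-3,11,15-trimethyl-7-methylidene-3-(triethylsilyloxy)hexadeca-10,14-dien-2-one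
Conditions: CrCl2 (3.5 equiv), Kishi oxazoline–sulfonamide ligand (antipode giving the R carbinol, 3.8 equiv, recovered), Et3N, NiCl2 (5 mol %), THF, rt
Reagents that add atoms: none
Why: Nozaki–Hiyama–Kishi coupling, in which the alkenyl–Cr(III) species adds only to the aldehyde (the hindered ketone is a spectator) and the chiral ligand on chromium selects the aldehyde face, setting the carbinol (C7 of the target) as R and installing the 1,1-disubstituted alkene directly.

Step 6
Reactants: 7 (3S,6R,10E)-6-hydroxy-3,11,15-trimethyl-7-methylidene-3-(triethylsilyloxy)hexadeca-10,14-dien-2-one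
Product: 8 (3S,6R,10E)-6-(tert-butyldimethylsilyloxy)-3,11,15-trimethyl-7-methylidene-3-(triethylsilyloxy)hexadeca-10,14-dien-2-one
Conditions: TBSCl, imidazole, DMF, rt
Reagents that add atoms: tert-butyldimethylsilyl chloride, CC(C)(C)[Si](C)(C)Cl
Why: Standard silylation of the secondary allylic alcohol, which keeps O7 out of the carbenoid step and distinct from O3 at the end.

Step 7
Reactants: 8 (3S,6R,10E)-6-(tert-butyldimethylsilyloxy)-3,11,15-trimethyl-7-methylidene-3-(triethylsilyloxy)hexadeca-10,14-dien-2-one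
Product: 10 (3S,6R,10E)-6-(tert-butyldimethylsilyloxy)-1-diazo-3,11,15-trimethyl-7-methylidene-3-(triethylsilyloxy)hexadeca-10,14-dien-2-one, via trifluoroacetyl diketone 9 (not isolated)
Conditions: LiHMDS, THF, −78 °C, then CF3CO2CH2CF3 (O=C(OCC(F)(F)F)C(F)(F)F); crude 9, MsN3, Et3N, H2O, MeCN, rt
Reagents that add atoms: methanesulfonyl azide, CS(=O)(=O)N=[N+]=[N-]
Why: Danheiser detrifluoroacetylative diazo transfer: the ketone can enolise only towards CH3 because the other α-carbon is quaternary, and Claisen trifluoroacetylation activates that carbon for diazo transfer with loss of the CF3CO group.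

Step 8
Reactants: 10 (3S,6R,10E)-6-(tert-butyldimethylsilyloxy)-1-diazo-3,11,15-trimethyl-7-methylidene-3-(triethylsilyloxy)hexadeca-10,14-dien-2-one
Product: 12 (1R,4S,7R,11E)-7-(tert-butyldimethylsilyloxy)-4,15-epoxycembra-8(19),11-dien-3-one, via cyclopropyl ketone 11 (not isolated)
Conditions: Cu(MeCN)4PF6 (10 mol %), (S,S)-tBu-box (12 mol %), CH2Cl2, 40 °C, syringe-pump addition of 10 over 12 h (final 2 mM); then concentrate to 0.05 M, −78 → −20 °C, TMSOTf (0.3 equiv), 2,6-di-tert-butyl-4-methylpyridine; aq NaHCO3, then 0.5 M HCl/THF, 0 °C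
Reagents that add atoms: none
Why: Proposed new method: the electrophilic Cu(I)–box keto-carbenoid adds to the most electron-rich and least hindered alkene, the remote Me2C=CH terminus, closing the 14-membered ring and a gem-dimethylcyclopropane in one event (intramolecular macrocyclic cyclopropanation of the Doyle type; the nearer C8=CH2 and C11=C12 alkenes would need strained 7- and 10/11-membered rings, copper disfavours C–H insertion, and the chiral ligand chooses the alkene face and so sets C1 as R, the C2 centre being erased next); TMSOTf then silylates the ketone, the conjugated cyclopropane bond C2–C15 ionises to the tertiary C15 cation and a silyl enol ether (homo-Michael, SN1-type opening, closest known case the HBr opening of carone), and the C4 silyl ether oxygen captures C15 in a six-membered ring with loss of Et3Si+, the enol ether giving the C3 ketone on work-up; C4 and C7 are untouched.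

Step 9
Reactants: 12 (1R,4S,7R,11E)-7-(tert-butyldimethylsilyloxy)-4,15-epoxycembra-8(19),11-dien-3-one
Product: 13 (1R,3R,4S,7R,11E)-7-(tert-butyldimethylsilyloxy)-4,15-epoxycembra-8(19),11-dien-3-ol
Conditions: (S)-Me-CBS (0.5 equiv), catecholborane (2 equiv), toluene, −78 → −40 °C
Reagents that add atoms: none
Why: Corey–Bakshi–Shibata reduction: with the quaternary C4 as the large group and C2H2 as the small one, the (S)-catalyst delivers hydride to give the 3R alcohol (same sense as aryl methyl ketones), and catecholborane at low temperature leaves the alkenes alone.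

Step 10
Reactants: 13 (1R,3R,4S,7R,11E)-7-(tert-butyldimethylsilyloxy)-4,15-epoxycembra-8(19),11-dien-3-ol
Product: 14 (1R,3R,4S,7R,11E)-7-(tert-butyldimethylsilyloxy)-4,15-epoxycembra-8(19),11-dien-3-yl acetate
Conditions: Ac2O, DMAP, pyridine, CH2Cl2, rt
Reagents that add atoms: acetic anhydride, CC(=O)OC(C)=O
Why: DMAP-catalysed acyl transfer to the only free hydroxyl, with retention at C3.

Step 11
Reactants: 14 (1R,3R,4S,7R,11E)-7-(tert-butyldimethylsilyloxy)-4,15-epoxycembra-8(19),11-dien-3-yl acetate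
Product: 15 (1R,3R,4S,7R,11E)-3-acetoxy-4,15-epoxycembra-8(19),11-dien-7-ol (target)
Conditions: HF·pyridine, pyridine, THF, 0 °C → rt
Reagents that add atoms: none
Why: Fluoride-driven Si–O cleavage frees the C7 allylic alcohol without touching the acetate, the ether bridge or the alkenes.

**Compound list**

1 | (S)-(+)-linalool | C=C[C@@](C)(O)CCC=C(C)C | starting material
2 | (3S)-3,7-dimethyl-3-(triethylsilyloxy)octa-1,6-diene | C=C[C@@](C)(O[Si](CC)(CC)CC)CCC=C(C)C | intermediate
3 | (3S)-3,7-dimethyl-3-(triethylsilyloxy)oct-6-en-2-one | CC(=O)[C@@](C)(O[Si](CC)(CC)CC)CCC=C(C)C | intermediate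
4 | (4S)-4-methyl-5-oxo-4-(triethylsilyloxy)hexanal | CC(=O)[C@@](C)(O[Si](CC)(CC)CC)CCC=O | intermediate
5 | (E)-geranylacetone | CC(=O)CC/C=C(\C)CCC=C(C)C | starting material
6 | (5E)-6,10-dimethylundeca-1,5,9-trien-2-yl trifluoromethanesulfonate | C=C(OS(=O)(=O)C(F)(F)F)CC/C=C(\C)CCC=C(C)C | intermediate
7 | (3S,6R,10E)-6-hydroxy-3,11,15-trimethyl-7-methylidene-3-(triethylsilyloxy)hexadeca-10,14-dien-2-one | CC(=O)[C@@](C)(O[Si](CC)(CC)CC)CC[C@@H](O)C(=C)CC/C=C(\C)CCC=C(C)C | intermediate
8 | (3S,6R,10E)-6-(tert-butyldimethylsilyloxy)-3,11,15-trimethyl-7-methylidene-3-(triethylsilyloxy)hexadeca-10,14-dien-2-one | CC(=O)[C@@](C)(O[Si](CC)(CC)CC)CC[C@@H](O[Si](C)(C)C(C)(C)C)C(=C)CC/C=C(\C)CCC=C(C)C | intermediate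
9 | (5S,8R,12E)-8-(tert-butyldimethylsilyloxy)-1,1,1-trifluoro-5,13,17-trimethyl-9-methylidene-5-(triethylsilyloxy)octadeca-12,16-diene-2,4-dione (trifluoroacetyl diketone) | O=C(CC(=O)[C@@](C)(O[Si](CC)(CC)CC)CC[C@@H](O[Si](C)(C)C(C)(C)C)C(=C)CC/C=C(\C)CCC=C(C)C)C(F)(F)F | intermediate
10 | (3S,6R,10E)-6-(tert-butyldimethylsilyloxy)-1-diazo-3,11,15-trimethyl-7-methylidene-3-(triethylsilyloxy)hexadeca-10,14-dien-2-one | [N-]=[N+]=CC(=O)[C@@](C)(O[Si](CC)(CC)CC)CC[C@@H](O[Si](C)(C)C(C)(C)C)C(=C)CC/C=C(\C)CCC=C(C)C | intermediate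
11 | (3S,6R,10E,14R)-6-(tert-butyldimethylsilyloxy)-3,11,15,15-tetramethyl-7-methylidene-3-(triethylsilyloxy)bicyclo[12.1.0]pentadec-10-en-2-one (cyclopropyl ketone; both epimers at the ketone-bearing cyclopropane CH) | O=C1[C@@](C)(O[Si](CC)(CC)CC)CC[C@@H](O[Si](C)(C)C(C)(C)C)C(=C)CC/C=C(\C)CC[C@@H]2C1C2(C)C | intermediate
12 | (1R,4S,7R,11E)-7-(tert-butyldimethylsilyloxy)-4,15-epoxycembra-8(19),11-dien-3-one | C=C1CC/C=C(\C)CC[C@@H]2CC(=O)[C@](C)(CC[C@H]1O[Si](C)(C)C(C)(C)C)OC2(C)C | intermediate
13 | (1R,3R,4S,7R,11E)-7-(tert-butyldimethylsilyloxy)-4,15-epoxycembra-8(19),11-dien-3-ol | C=C1CC/C=C(\C)CC[C@@H]2C[C@@H](O)[C@](C)(CC[C@H]1O[Si](C)(C)C(C)(C)C)OC2(C)C | intermediate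
14 | (1R,3R,4S,7R,11E)-7-(tert-butyldimethylsilyloxy)-4,15-epoxycembra-8(19),11-dien-3-yl acetate | C=C1CC/C=C(\C)CC[C@@H]2C[C@@H](OC(C)=O)[C@](C)(CC[C@H]1O[Si](C)(C)C(C)(C)C)OC2(C)C | intermediate
15 | (1R,3R,4S,7R,11E)-3-acetoxy-4,15-epoxycembra-8(19),11-dien-7-ol | C=C1CC/C=C(\C)CC[C@@H]2C[C@@H](OC(C)=O)[C@](C)(CC[C@H]1O)OC2(C)C | target

**Step count**

Total step count: 11. Longest linear sequence: 10 steps (1 → 15 through steps 1–3 and 5–11).

**Three steps most likely to fail**

Step 5. Ligand control at the new carbinol may be poor, and which ligand antipode gives R has to be found by experiment. The fallback sets out from 4 and 6 and comes back at 7. The coupling is run without chiral ligand (CrCl2, NiCl2 cat., DMF), which gives 7 mixed with its carbinol epimer (3S,6S,10E)-6-hydroxy-3,11,15-trimethyl-7-methylidene-3-(triethylsilyloxy)hexadeca-10,14-dien-2-one F1. MnO2 then oxidises the allylic alcohol of the mixture to the cross-conjugated enone (3S,10E)-3,11,15-trimethyl-7-methylidene-3-(triethylsilyloxy)hexadeca-10,14-diene-2,6-dione F2. (S)-Me-CBS/catecholborane at −78 °C reduces the unhindered enone carbonyl (alkenyl group as the large one) ahead of the α-quaternary methyl ketone, so the stereocentre is set by reduction instead of by C–C bond formation, and 7 is regained.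

Step 8. Three things can go wrong:
- the carbenoid may add to C8=CH2 or insert into C–H instead of reaching the remote alkene;
- the face of attack (C1) must be matched to the ligand antipode by experiment;
- the C15 cation may be taken by the C11=C12 alkene across the ring or by the enol oxygen.

The fallback sets out from 8 and comes back at 12, replacing the carbenoid by a radical and then a cation. The kinetic silyl enol ether of 8 (LiHMDS, TMSCl) is iodinated with NIS to the α-iodo ketone (3S,6R,10E)-6-(tert-butyldimethylsilyloxy)-1-iodo-3,11,15-trimethyl-7-methylidene-3-(triethylsilyloxy)hexadeca-10,14-dien-2-one F1... corrected label: F3. Et3B/O2 in benzene at 2 mM starts an iodine-atom-transfer radical macrocyclisation in which the electrophilic α-keto radical adds to the Me2C=CH terminus and the tertiary radical takes iodine, giving (1R,4S,7R,11E)-7-(tert-butyldimethylsilyloxy)-15-iodo-4-(triethylsilyloxy)cembra-8(19),11-dien-3-one F4 (formed with its C1 epimer, separated). AgOTf with 2,6-di-tert-butyl-4-methylpyridine in CH2Cl2 at −40 °C ionises the C15–I bond and the C4 oxygen closes the pyran with loss of the triethylsilyl group, which gives 12.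

Step 9. The face of the C3 carbonyl away from the macrocyclic bridge is the more open one and leads to the wrong epimer, so the substrate may override the catalyst. The fallback sets out from 12 and comes back at 13, using inversion instead of face-selective reduction. L-Selectride (THF, −78 °C) attacks from the open face and gives (1R,3S,4S,7R,11E)-7-(tert-butyldimethylsilyloxy)-4,15-epoxycembra-8(19),11-dien-3-ol F5. A Mitsunobu reaction (4-nitrobenzoic acid, PPh3, DIAD, toluene) inverts C3 to (1R,3R,4S,7R,11E)-7-(tert-butyldimethylsilyloxy)-4,15-epoxycembra-8(19),11-dien-3-yl 4-nitrobenzoate F6, and K2CO3 in methanol releases 13.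

**Further compounds**

F1 | step 5 | (3S,6S,10E)-6-hydroxy-3,11,15-trimethyl-7-methylidene-3-(triethylsilyloxy)hexadeca-10,14-dien-2-one | CC(=O)[C@@](C)(O[Si](CC)(CC)CC)CC[C@H](O)C(=C)CC/C=C(\C)CCC=C(C)C
F2 | step 5 | (3S,10E)-3,11,15-trimethyl-7-methylidene-3-(triethylsilyloxy)hexadeca-10,14-diene-2,6-dione | CC(=O)[C@@](C)(O[Si](CC)(CC)CC)CCC(=O)C(=C)CC/C=C(\C)CCC=C(C)C
F3 | step 8 | (3S,6R,10E)-6-(tert-butyldimethylsilyloxy)-1-iodo-3,11,15-trimethyl-7-methylidene-3-(triethylsilyloxy)hexadeca-10,14-dien-2-one | ICC(=O)[C@@](C)(O[Si](CC)(CC)CC)CC[C@@H](O[Si](C)(C)C(C)(C)C)C(=C)CC/C=C(\C)CCC=C(C)C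
F4 | step 8 | (1R,4S,7R,11E)-7-(tert-butyldimethylsilyloxy)-15-iodo-4-(triethylsilyloxy)cembra-8(19),11-dien-3-one | C=C1CC/C=C(\C)CC[C@@H](C(C)(C)I)CC(=O)[C@](C)(CC[C@H]1O[Si](C)(C)C(C)(C)C)O[Si](CC)(CC)CC
F5 | step 9 | (1R,3S,4S,7R,11E)-7-(tert-butyldimethylsilyloxy)-4,15-epoxycembra-8(19),11-dien-3-ol | C=C1CC/C=C(\C)CC[C@@H]2C[C@H](O)[C@](C)(CC[C@H]1O[Si](C)(C)C(C)(C)C)OC2(C)C
F6 | step 9 | (1R,3R,4S,7R,11E)-7-(tert-butyldimethylsilyloxy)-4,15-epoxycembra-8(19),11-dien-3-yl 4-nitrobenzoate | C=C1CC/C=C(\C)CC[C@@H]2C[C@@H](OC(=O)c3ccc(cc3)[N+](=O)[O-])[C@](C)(CC[C@H]1O[Si](C)(C)C(C)(C)C)OC2(C)C
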